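**Retrosynthetic overview**
1. Feature: ring A (C1–OH, C2–OAr, C3–Br, C6–Br, C4–H, C5–H) carries bromine ortho to each oxygen-bearing carbon and hydrogen para to each. Electrophilic bromination of a catechol ether gives the opposite pattern, whereas the two α-carbons of a 3,4-dioxygenated thiophene take bromine in exactly these positions.
2. Last disconnection: the O–CH3 bond at C1. Key disconnection: C3–C4 and C5–C6 of ring A, leading back to a 2,5-dibromo-3-aryloxy-4-methoxythiophene 1,1-dioxide (C6, C1, C2, C3) and ethyl vinyl ether (C4, C5), with loss of SO2 and ethanol.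
3. The sulfone comes from S-oxidation of the tetrabromide, which comes from α,α'-dibromination of 3-(2,4-dibromophenoxy)-4-methoxythiophene.
4. The C2–O–C1' ether bond is made at room temperature by Chan–Lam–Evans coupling of a 3-thienylboronic acid with 2,4-dibromophenol, so ring B arrives with both bromines. Ortho-bromination of a 4-bromophenyl aryl ether needs Lewis-acid forcing, which a 2,5-dibromo-3,4-dialkoxythiophene should not survive.
5. Ring order: ring B is bought, the thiophene is bought and decorated, and ring A is formed from the thiophene in the penultimate step.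

Key step: step 6

Remark: the target has no stereocentre, and its tri-ortho-substituted diaryl ether axis rotates freely. It is therefore achiral and no enantiocontrol is needed.

Step 1
Reactants: 1 3,4-dibromothiophene; 2 sodium methoxide
Product: 3 3-bromo-4-methoxythiophene
Conditions: 2 (1.2 equiv, 25 wt % in MeOH), CuI (10 mol %), NMP, 100 °C; fractional distillation
Reagents that add atoms: none
Why: This is a copper-catalysed Ullmann-type methoxylation of a 3-bromothiophene, in which the first methoxy group enriches the ring and slows the second substitution, so limiting methoxide should stop at the mono-ether, separable from 1 and the dimethoxy compound.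

Step 2
Reactants: 3 3-bromo-4-methoxythiophene
Product: 6 (4-methoxythiophen-3-yl)boronic acid, via (4-methoxythiophen-3-yl)lithium 4 (not isolated), via lithium triisopropoxy(4-methoxythiophen-3-yl)borate 5 (not isolated)
Conditions: B(OiPr)3 (1.3 equiv) present, n-BuLi (1.1 equiv) added last, THF–PhMe, −78 → −20 °C; 1 M HCl
Reagents that add atoms: triisopropyl borate, CC(C)OB(OC(C)C)OC(C)C; water, O
Why: In this lithiation–borylation, bromine–lithium exchange at −78 °C outruns both α-deprotonation and attack of n-BuLi on the borate, and the in situ quench traps the 3-thienyllithium before it can isomerise to the 2-lithio species.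

Step 3
Reactants: 6 (4-methoxythiophen-3-yl)boronic acid (2 equiv); 7 2,4-dibromophenol
Product: 8 3-(2,4-dibromophenoxy)-4-methoxythiophene
Conditions: Cu(OAc)2 (2 equiv), pyridine (5 equiv), 4 Å MS, CH2Cl2, dry air, rt
Reagents that add atoms: none
Why: The Chan–Lam–Evans oxidative C–O coupling transfers the electron-rich thienyl group from boron to the copper phenoxide at room temperature, tolerates ortho-halogenated phenols and leaves the C–Br bonds untouched, unlike a hot Cu(I) or Pd(0) coupling.

Step 4
Reactants: 8 3-(2,4-dibromophenoxy)-4-methoxythiophene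
Product: 9 2,5-dibromo-3-(2,4-dibromophenoxy)-4-methoxythiophene
Conditions: NBS (2.1 equiv), DMF, 0 °C → rt, dark; product kept cold and used promptly
Reagents that add atoms: N-bromosuccinimide (NBS), O=C1CCC(=O)N1Br
Why: In this electrophilic aromatic bromination both free thiophene carbons are α to sulfur and ortho to an oxygen donor, which makes them far more reactive than the twice-brominated ring B, so exactly two bromines should enter.

Step 5
Reactants: 9 2,5-dibromo-3-(2,4-dibromophenoxy)-4-methoxythiophene
Product: 11 2,5-dibromo-3-(2,4-dibromophenoxy)-4-methoxythiophene 1,1-dioxide, via 2,5-dibromo-3-(2,4-dibromophenoxy)-4-methoxythiophene 1-oxide 10 (not isolated)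
Conditions: mCPBA (4 equiv), ClCH2CH2Cl, rt → 50 °C, dark; cold aq Na2SO3/NaHCO3 wash
Reagents that add atoms: 3-chloroperoxybenzoic acid (mCPBA), OOC(=O)c1cccc(Cl)c1
Why: In this peracid S-oxidation of a tetrasubstituted thiophene via its 1-oxide, the full substitution blocks Diels–Alder dimerisation of 10 and 11, the two oxygen donors keep sulfur nucleophilic despite the α-bromines, and ring B is too deactivated to be oxidised.

Step 6
Reactants: 11 2,5-dibromo-3-(2,4-dibromophenoxy)-4-methoxythiophene 1,1-dioxide; 12 ethyl vinyl ether
Product: 15 1,4-dibromo-2-(2,4-dibromophenoxy)-3-methoxybenzene, via 1,4-dibromo-2-(2,4-dibromophenoxy)-5-ethoxy-3-methoxy-7-thiabicyclo[2.2.1]hept-2-ene 7,7-dioxide 13 (not isolated), via 1,4-dibromo-2-(2,4-dibromophenoxy)-5-ethoxy-3-methoxycyclohexa-1,3-diene 14 (not isolated)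
Conditions: 12 (15 equiv), BHT (cat.), PhMe, sealed tube, 100–110 °C; evaporate; p-TsOH·H2O (10 mol %), PhMe, 60 °C
Reagents that add atoms: none
Why: Sulfone 11 is a non-aromatic, electron-poor cyclic diene whose two C–Br termini add the electron-rich alkene 12 in a concerted inverse-electron-demand [4+2] cycloaddition to give the SO2-bridged adduct 13, which loses SO2 cheletropically at the reaction temperature to give diene 14; acid then ionises the allylic C5–OEt bond to a cyclohexadienyl cation stabilised by the C1 methoxy group, and loss of a C4 proton gives arene 15. The closest known reaction type is the Diels–Alder/SO2-extrusion benzannulation of tetrahalo- and 2,5-dihalothiophene 1,1-dioxides with alkenes, here with an enol ether serving as the acetylene equivalent. Ring A closes as a six-membered carbocycle by intermolecular [4+2] cycloaddition, forming C3–C4 and C5–C6, with C6, C1, C2 and C3 coming from the thiophene and C4 and C5 from 12. The stereocentres of 13 and 14 and the orientation of 12 do not matter, because every isomer loses its ethoxy group and converges on achiral 15. Cross-addition must beat self-dimerisation, and this is secured by the fully substituted C=C bonds of 11, which make it a poor dienophile, and by the large excess of unhindered 12. Ethanol must leave rather than HBr, and this is secured because both bromines of 14 sit on sp2 carbons, so only the ethoxy group is a leaving group on an sp3 carbon next to a CH2.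

Step 7
Reactants: 15 1,4-dibromo-2-(2,4-dibromophenoxy)-3-methoxybenzene
Product: 17 3,6-dibromo-2-(2,4-dibromophenoxy)phenol, via dibromo[3,6-dibromo-2-(2,4-dibromophenoxy)phenoxy]borane 16 (not isolated)
Conditions: BBr3 (2 equiv, 1 M in CH2Cl2), CH2Cl2, −78 °C → rt; H2O, 0 °C
Reagents that add atoms: none
Why: In this Lewis-acid aryl methyl ether cleavage BBr3 binds the methoxy oxygen and bromide attacks the methyl carbon (SN2), while the diaryl ether has no sp3 C–O bond to cleave and the aryl bromides are inert.

**Compound list**
1 | 3,4-dibromothiophene | Brc1cscc1Br | starting material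
2 | sodium methoxide | [Na+].[O-]C | starting material
3 | 3-bromo-4-methoxythiophene | COc1cscc1Br | intermediate
4 | (4-methoxythiophen-3-yl)lithium | [Li]c1cscc1OC | intermediate
5 | lithium triisopropoxy(4-methoxythiophen-3-yl)borate | [Li+].COc1cscc1[B-](OC(C)C)(OC(C)C)OC(C)C | intermediate
6 | (4-methoxythiophen-3-yl)boronic acid | COc1cscc1B(O)O | intermediate
7 | 2,4-dibromophenol | Oc1ccc(Br)cc1Br | starting material
8 | 3-(2,4-dibromophenoxy)-4-methoxythiophene | COc1cscc1Oc1ccc(Br)cc1Br | intermediate
9 | 2,5-dibromo-3-(2,4-dibromophenoxy)-4-methoxythiophene | COc1c(Br)sc(Br)c1Oc1ccc(Br)cc1Br | intermediate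
10 | 2,5-dibromo-3-(2,4-dibromophenoxy)-4-methoxythiophene 1-oxide | COC1=C(Br)S(=O)C(Br)=C1Oc1ccc(Br)cc1Br | intermediate
11 | 2,5-dibromo-3-(2,4-dibromophenoxy)-4-methoxythiophene 1,1-dioxide | COC1=C(Br)S(=O)(=O)C(Br)=C1Oc1ccc(Br)cc1Br | intermediate
12 | ethyl vinyl ether | C=COCC | starting material
13 | 1,4-dibromo-2-(2,4-dibromophenoxy)-5-ethoxy-3-methoxy-7-thiabicyclo[2.2.1]hept-2-ene 7,7-dioxide (racemic; drawn as the regioisomer expected from bonding of the vinyl ether CH2 to the terminus next to C–OAr; regio- and endo/exo isomers all converge on 15) | CCOC1CC2(Br)C(Oc3ccc(Br)cc3Br)=C(OC)C1(Br)S2(=O)=O | intermediate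
14 | 1,4-dibromo-2-(2,4-dibromophenoxy)-5-ethoxy-3-methoxycyclohexa-1,3-diene (racemic) | CCOC1CC(Br)=C(Oc2ccc(Br)cc2Br)C(OC)=C1Br | intermediate
15 | 1,4-dibromo-2-(2,4-dibromophenoxy)-3-methoxybenzene | COc1c(Br)ccc(Br)c1Oc1ccc(Br)cc1Br | intermediate
16 | dibromo[3,6-dibromo-2-(2,4-dibromophenoxy)phenoxy]borane | BrB(Br)Oc1c(Br)ccc(Br)c1Oc1ccc(Br)cc1Br | intermediate
17 | 3,6-dibromo-2-(2,4-dibromophenoxy)phenol (achiral) | Oc1c(Br)ccc(Br)c1Oc1ccc(Br)cc1Br | target

Total step count: 7. Longest linear sequence: 7 steps, from 1 to 17.

**Steps most likely to fail**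

Risk 1 (step 6). The two oxygen donors on the internal diene carbons raise the LUMO. The polar cycloaddition may then be too slow, and three processes could overtake it:
- thermal decay of the sulfone
- displacement of the aryloxy group by liberated ethanol
- cationic polymerisation of the vinyl ether

The fallback sets out from 11 and replaces polarity matching by strain activation. Heating 11 with norbornadiene (5 equiv) in xylene at 130–140 °C should give 5,8-dibromo-6-(2,4-dibromophenoxy)-7-methoxy-1,4,4a,5,8,8a-hexahydro-1,4-methano-5,8-epithionaphthalene S,S-dioxide F1. This loses SO2 to give 5,8-dibromo-6-(2,4-dibromophenoxy)-7-methoxy-1,4,4a,8a-tetrahydro-1,4-methanonaphthalene F2. A retro-Diels–Alder loss of cyclopentadiene at the same temperature aromatises ring A, and the fallback comes back to the route at 15.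

Risk 2 (step 5). Oxygen transfer may go to the electron-rich ring carbons instead of sulfur. It may also stall at the sulfoxide, which is then consumed by self-condensation before the second oxidation. The fallback sets out from 9 and stops deliberately at the sulfoxide level, using mCPBA (1.1 equiv) and BF3·OEt2 in CH2Cl2 at −20 °C with a basic work-up. The 1-oxide 10 is isolated cold and used as the diene, because thiophene 1-oxides cycloadd to alkenes at or below room temperature. With 12 in CH2Cl2 at 0 °C → rt it should give 1,4-dibromo-2-(2,4-dibromophenoxy)-5-ethoxy-3-methoxy-7-thiabicyclo[2.2.1]hept-2-ene 7-oxide F3. Heating F3 in toluene extrudes sulfur monoxide, and the fallback comes back to the route at 14, which is aromatised with acid as in step 6.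

Risk 3 (step 3). Aryl transfer to an acidic, ortho-brominated phenoxide may be slow. The ortho-methoxy boronic acid is then lost by protodeboronation, oxidative hydroxylation or homocoupling. The fallback sets out from 3 and reverses the polarity of the thiophene partner. A copper-catalysed aromatic Finkelstein exchange (NaI, CuI, trans-N,N'-dimethylcyclohexane-1,2-diamine, dioxane, 110 °C) gives 3-iodo-4-methoxythiophene F4. This is joined to 7 by a chemoselective Ullmann ether coupling (CuI, picolinic acid, Cs2CO3, DMSO, 80–90 °C). At that temperature the thienyl C–I bond should be activated well before the C–Br bonds of the electron-rich phenoxide. The fallback comes back to the route at 8.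

**Further compounds**
F1 | step 6 | 5,8-dibromo-6-(2,4-dibromophenoxy)-7-methoxy-1,4,4a,5,8,8a-hexahydro-1,4-methano-5,8-epithionaphthalene S,S-dioxide (racemic) | COC1=C(Oc2ccc(Br)cc2Br)C2(Br)C3C4CC(C=C4)C3C1(Br)S2(=O)=O
F2 | step 6 | 5,8-dibromo-6-(2,4-dibromophenoxy)-7-methoxy-1,4,4a,8a-tetrahydro-1,4-methanonaphthalene (racemic) | COC1=C(Br)C2C3CC(C=C3)C2C(Br)=C1Oc1ccc(Br)cc1Br
F3 | step 5 | 1,4-dibromo-2-(2,4-dibromophenoxy)-5-ethoxy-3-methoxy-7-thiabicyclo[2.2.1]hept-2-ene 7-oxide (racemic) | CCOC1CC2(Br)C(Oc3ccc(Br)cc3Br)=C(OC)C1(Br)S2=O
F4 | step 3 | 3-iodo-4-methoxythiophene | COc1cscc1I
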